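The 4 questions ask which form holds most of the substrate at the end of each of two flasks, and how much it holds.

- beta: substrate 0.80 M; precatalyst 0.80 mM; impurity 0.18 mM; time 15 h
- epsilon: substrate 0.80 M; precatalyst 0.80 mM; impurity 0.27 mM; time 15 h

    substrate + free catalyst → catalyst intermediate (k1 = 4870 L mol⁻¹ h⁻¹)
    2 substrate → homo dimer (k2 = 0.0103 L mol⁻¹ h⁻¹)
    free catalyst + impurity → spent catalyst (k3 = 4.81 × 10⁵ L mol⁻¹ h⁻¹)
    catalyst intermediate → free catalyst + product (k4 = 287 h⁻¹)
    precatalyst → free catalyst (k5 = 0.0397 h⁻¹)

* which of these there is most of at the end, counted by the substrate in it, beta (substrate / catalyst intermediate / product)
* which of these there is most of at the end, counted by the substrate in it, epsilon (substrate / catalyst intermediate / product)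
* final amount of the leader among these, as a percentage of the substrate charged, in beta
* final amount of the leader among these, as a percentage of the substrate charged, in epsilon

- in percentages every species weighs as the substrate in it: one homo dimer counts as two
- a step written with two of one species runs at k times the square of its concentration and takes two of it each time
- run time (beta): 15 h

Two chemists turn the constants into times at the charged amounts and part over the impurity. The catalyst intermediate lasts 12.5 s by step 4, release from precatalyst has a half-life of 17 h, and the first half-life of substrate going to homo dimer is 60.7 h.

The first chemist treats the impurity as a poison, since its constant with free catalyst is 98.8 times the constant of substrate with free catalyst. She expects little product, and second-order dimerisation over 15 h then leaves 80.2% of the substrate in both beta and epsilon.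

The second chemist treats the impurity as a titrant: each impurity takes one catalyst and is gone, and its charge is smaller than the precatalyst charge in beta and in epsilon, so it is the limiting reagent of the poisoning. Release matches the impurity charge at ln[precatalyst/(precatalyst − impurity)] divided by the release constant 0.0397 h⁻¹, which is 6.42 h in beta and 10.4 h in epsilon, both shorter than the run. This is the clearing time, an induction period.

I reckon with the second chemist. Past the clearing time, working catalyst is the amount released minus the impurity charged. It turns at 287 h⁻¹ times the share held as catalyst intermediate, 93.1% at the charged substrate, with a Michaelis constant of 58.9 mM. Summed to the end, this makes product of 27.1% in beta and 7.09% in epsilon. Taken from the first chemist's 80.2%, that leaves substrate at 53.1% in beta and 73.1% in epsilon, by this reckoning more than product in each flask.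

The forecast takes the same side, that the impurity “titrates the released catalyst”, and gives substrate in beta at 53% and substrate in epsilon at 71%, the last lower than my 73.1%.

The simulation gives substrate leading beta at 53.7%, with product at 28.9%, and substrate leading epsilon at 71.1%, with product at 9.92%. At 7.50 h, later than beta's clearing time and earlier than epsilon's, the impurity stands at 3.98% of its charge in beta and 26.7% in epsilon.

The first chemist's view has its region in a neighbour flask, beta with 7.2 × 10⁻⁴ M of impurity. Its clearing time is 58.0 h, against 6.42 h in beta and longer than the 15 h run. Release by the end reaches 0.359 mM, less than that impurity charge, so the count of working catalyst does not begin within the run, and substrate should stay near 80.2%. That flask ends with product at 0.618%, impurity at 50% of its charge and substrate at 79.7%.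

Its constants are assumed, and the outcome is calculated.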